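**Strategy.** Ring A is cut across two of its ring bonds: the methoxy-bearing carbon and the three CH carbons next to it (C1–C4 of 1-methoxycyclohexa-1,3-diene) are joined to the chain-bearing carbon and the remaining ring carbon, which arrive as the β- and α-carbons of an alkynoate. A single thermal operation, [4+2] cycloaddition then ethylene loss, forms both C–C bonds and the arene with the methyl ether already in place, so no phenol is ever methylated selectively. The precursor is a benzyl 5-arylpent-2-ynoate bearing the complete O-benzylated B–C–D diaryl ether; its regiocontrolling ester ends between OMe and chain and is excised by protodecarboxylation after hydrogenolysis.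

Key step: step 7

Remarks on the chemistry:
- The target has no stereocentre, stereoaxis or stereogenic double bond, so the SMILES defines one achiral compound and no stereocontrol is needed.
- 1-Methoxycyclohexa-1,3-diene is assumed to be bought as the technical-grade liquid. Its usual companions, the unconjugated 1,4-isomer and anisole, are inert diluents, and the diene is used in excess.

**Step 1**
Reactants: 1 4-ethenylphenyl acetate (4-acetoxystyrene); 2 1-(benzyloxy)-3-bromobenzene
Product: 5 4-{2-[3-(benzyloxy)phenyl]ethyl}phenol, via B-alkyl-9-BBN aryl acetate 3 (not isolated), via B-alkyl-9-BBN phenol 4 (not isolated)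
Conditions: 9-BBN, THF, 0 °C to rt; 3 M aq NaOH, rt; then 2, PdCl2(dppf) (3 mol %), 65 °C; aq NH4Cl/HCl work-up
Reagents that add atoms: none
Why: Anti-Markovnikov hydroboration of the styrene with 9-BBN followed by B-alkyl Suzuki–Miyaura coupling with the aryl bromide forms the sp3–sp2 bond of the C–D bibenzyl directly, and the aqueous hydroxide that activates the borane also saponifies the aryl acetate, so no alkene has to be reduced beside the benzyl ether.

**Step 2**
Reactants: 6 methyl 3-(4-hydroxyphenyl)propanoate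
Product: 7 methyl 3-(3-bromo-4-hydroxyphenyl)propanoate
Conditions: NBS (1.0 equiv), TsOH·H2O (10 mol %), MeOH, rt
Reagents that add atoms: N-bromosuccinimide, O=C1CCC(=O)N1Br
Why: Electrophilic aromatic bromination of a para-blocked phenol can only occur ortho to the hydroxyl, and NBS with catalytic sulfonic acid in methanol is an established way to stop at mono-bromination.

**Step 3**
Reactants: 7 methyl 3-(3-bromo-4-hydroxyphenyl)propanoate
Product: 8 methyl 3-[4-(benzyloxy)-3-bromophenyl]propanoate
Conditions: BnBr, K2CO3, DMF, rt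
Reagents that add atoms: benzyl bromide, BrCc1ccccc1
Why: Williamson ether synthesis on the phenoxide proceeds cleanly at room temperature and leaves the methyl ester untouched.

**Step 4**
Reactants: 8 methyl 3-[4-(benzyloxy)-3-bromophenyl]propanoate; 5 4-{2-[3-(benzyloxy)phenyl]ethyl}phenol
Product: 9 methyl 3-[4-(benzyloxy)-3-(4-{2-[3-(benzyloxy)phenyl]ethyl}phenoxy)phenyl]propanoate
Conditions: CuI (10 mol %), picolinic acid (20 mol %), K3PO4, DMSO, 90 °C, Ar
Reagents that add atoms: none
Why: Ligand-accelerated Ullmann diaryl ether synthesis with the Cu/picolinic acid system is established for ortho-substituted, electron-rich aryl bromides and unhindered phenols under conditions mild enough for a methyl ester and benzyl ethers.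

**Step 5**
Reactants: 9 methyl 3-[4-(benzyloxy)-3-(4-{2-[3-(benzyloxy)phenyl]ethyl}phenoxy)phenyl]propanoate
Product: 11 1-(benzyloxy)-4-(but-3-yn-1-yl)-2-(4-{2-[3-(benzyloxy)phenyl]ethyl}phenoxy)benzene, via aldehyde 10 (not isolated)
Conditions: DIBAL-H (1.2 equiv), CH2Cl2, −78 °C; then MeOH, Ohira–Bestmann reagent, K2CO3, −78 °C to rt; Rochelle salt work-up
Reagents that add atoms: dimethyl (1-diazo-2-oxopropyl)phosphonate, COP(=O)(OC)C(=[N+]=[N-])C(C)=O
Why: DIBAL-H half-reduction at −78 °C stops at the tetrahedral aluminium hemiacetal, which releases aldehyde 10 on methanol quench, and this is homologated in the same flask by the Ohira–Bestmann variant of the Seyferth–Gilbert reaction, a known one-pot ester-to-terminal-alkyne protocol that avoids handling the aldehyde.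

**Step 6**
Reactants: 11 1-(benzyloxy)-4-(but-3-yn-1-yl)-2-(4-{2-[3-(benzyloxy)phenyl]ethyl}phenoxy)benzene
Product: 12 benzyl 5-[4-(benzyloxy)-3-(4-{2-[3-(benzyloxy)phenyl]ethyl}phenoxy)phenyl]pent-2-ynoate
Conditions: n-BuLi (1.05 equiv), THF, −78 °C; then ClCO2Bn, −78 to 0 °C
Reagents that add atoms: benzyl chloroformate, O=C(Cl)OCc1ccccc1
Why: The terminal alkyne C–H is by far the most acidic site and is deprotonated selectively at −78 °C, and C-acylation of the lithium acetylide with a chloroformate is the standard route to 2-alkynoates.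

**Step 7**
Reactants: 12 benzyl 5-[4-(benzyloxy)-3-(4-{2-[3-(benzyloxy)phenyl]ethyl}phenoxy)phenyl]pent-2-ynoate; 13 1-methoxycyclohexa-1,3-diene
Product: 15 benzyl 2-{2-[4-(benzyloxy)-3-(4-{2-[3-(benzyloxy)phenyl]ethyl}phenoxy)phenyl]ethyl}-6-methoxybenzoate, via bicyclo[2.2.2]octadiene adduct 14 (not isolated)
Conditions: 13 (6 equiv), BHT (5 mol %), o-xylene, base-washed sealed tube, 170 °C
Reagents that add atoms: none
Why: The electron-rich 1-methoxydiene (HOMO) and the electron-poor alkynoate (LUMO) should combine in a concerted thermal Diels–Alder reaction, C4 of the diene bonding to the chain-bearing β-carbon and C1 (bearing OMe) to the ester-bearing α-carbon, to give the 1-methoxybicyclo[2.2.2]octa-2,5-diene 14, which at the same temperature loses its saturated two-carbon bridge as ethylene by retro-[4+2]. The closest known reaction type is the Alder–Rickert synthesis of 6-alkyl-2-methoxybenzoates from 1-methoxycyclohexa-1,3-dienes and 2-alkynoates. Ring A is closed by this intermolecular [4+2] cycloaddition, in which both new ring bonds form in one pericyclic event, and it becomes aromatic through the cycloreversion, which is irreversible because ethylene escapes and an arene is gained. No stereocentre remains, since the two bridgehead centres of racemic 14 are erased on aromatisation. The selectivity required is regiochemical (ester ortho to OMe, chain meta to it) and is secured by the donor methoxy group at the diene terminus, which puts the larger HOMO coefficient on C4, and by the ester acceptor, which puts the larger LUMO coefficient on the β-carbon. The alkyne is the only dienophile in 12 and the benzyl ester and ethers are thermally stable, so no chemoselectivity problem is expected.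

**Step 8**
Reactants: 15 benzyl 2-{2-[4-(benzyloxy)-3-(4-{2-[3-(benzyloxy)phenyl]ethyl}phenoxy)phenyl]ethyl}-6-methoxybenzoate
Product: 16 2-{2-[4-hydroxy-3-(4-{2-[3-hydroxyphenyl]ethyl}phenoxy)phenyl]ethyl}-6-methoxybenzoic acid
Conditions: H2 (1 atm), 10 % Pd/C, EtOAc/MeOH, rt
Reagents that add atoms: none
Why: Catalytic hydrogenolysis cleaves the benzyl ester at its O–CH2 bond, which sidesteps the slow acyl substitution of a 2,6-disubstituted benzoate, and removes both aryl benzyl ethers in the same operation while the methyl ether and the diaryl ether are inert.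

**Step 9**
Reactants: 16 2-{2-[4-hydroxy-3-(4-{2-[3-hydroxyphenyl]ethyl}phenoxy)phenyl]ethyl}-6-methoxybenzoic acid
Product: 17 2-{4-[2-(3-hydroxyphenyl)ethyl]phenoxy}-4-[2-(3-methoxyphenyl)ethyl]phenol
Conditions: Ag2CO3 (10 mol %), AcOH (5 mol %), DMSO, 120 °C, Ar
Reagents that add atoms: none
Why: Silver-catalysed protodecarboxylation proceeds through a silver carboxylate that extrudes CO2 to an aryl-silver species and is then protonated, a process that is accelerated when the carboxyl group is flanked by ortho substituents as here (OMe and alkyl), and the catalytic, weakly basic conditions should leave the two phenols alone.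

**Compound list**
1 | 4-ethenylphenyl acetate (4-acetoxystyrene) | CC(=O)Oc1ccc(C=C)cc1 | starting material
2 | 1-(benzyloxy)-3-bromobenzene | Brc1cccc(OCc2ccccc2)c1 | starting material
3 | 4-[2-(9-borabicyclo[3.3.1]nonan-9-yl)ethyl]phenyl acetate | CC(=O)Oc1ccc(CCB2C3CCCC2CCC3)cc1 | intermediate
4 | 4-[2-(9-borabicyclo[3.3.1]nonan-9-yl)ethyl]phenol (present as its sodium phenoxide/borate) | Oc1ccc(CCB2C3CCCC2CCC3)cc1 | intermediate
5 | 4-{2-[3-(benzyloxy)phenyl]ethyl}phenol | Oc1ccc(CCc2cccc(OCc3ccccc3)c2)cc1 | intermediate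
6 | methyl 3-(4-hydroxyphenyl)propanoate | COC(=O)CCc1ccc(O)cc1 | starting material
7 | methyl 3-(3-bromo-4-hydroxyphenyl)propanoate | COC(=O)CCc1ccc(O)c(Br)c1 | intermediate
8 | methyl 3-[4-(benzyloxy)-3-bromophenyl]propanoate | COC(=O)CCc1ccc(OCc2ccccc2)c(Br)c1 | intermediate
9 | methyl 3-[4-(benzyloxy)-3-(4-{2-[3-(benzyloxy)phenyl]ethyl}phenoxy)phenyl]propanoate | COC(=O)CCc1ccc(OCc2ccccc2)c(Oc2ccc(CCc3cccc(OCc4ccccc4)c3)cc2)c1 | intermediate
10 | 3-[4-(benzyloxy)-3-(4-{2-[3-(benzyloxy)phenyl]ethyl}phenoxy)phenyl]propanal | O=CCCc1ccc(OCc2ccccc2)c(Oc2ccc(CCc3cccc(OCc4ccccc4)c3)cc2)c1 | intermediate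
11 | 1-(benzyloxy)-4-(but-3-yn-1-yl)-2-(4-{2-[3-(benzyloxy)phenyl]ethyl}phenoxy)benzene | C#CCCc1ccc(OCc2ccccc2)c(Oc2ccc(CCc3cccc(OCc4ccccc4)c3)cc2)c1 | intermediate
12 | benzyl 5-[4-(benzyloxy)-3-(4-{2-[3-(benzyloxy)phenyl]ethyl}phenoxy)phenyl]pent-2-ynoate | O=C(OCc1ccccc1)C#CCCc1ccc(OCc2ccccc2)c(Oc2ccc(CCc3cccc(OCc4ccccc4)c3)cc2)c1 | intermediate
13 | 1-methoxycyclohexa-1,3-diene | COC1=CC=CCC1 | starting material
14 | benzyl 3-{2-[4-(benzyloxy)-3-(4-{2-[3-(benzyloxy)phenyl]ethyl}phenoxy)phenyl]ethyl}-1-methoxybicyclo[2.2.2]octa-2,5-diene-2-carboxylate (racemic, transient) | COC12CCC(C=C1)C(CCc3ccc(OCc4ccccc4)c(Oc4ccc(CCc5cccc(OCc6ccccc6)c5)cc4)c3)=C2C(=O)OCc1ccccc1 | intermediate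
15 | benzyl 2-{2-[4-(benzyloxy)-3-(4-{2-[3-(benzyloxy)phenyl]ethyl}phenoxy)phenyl]ethyl}-6-methoxybenzoate | O=C(OCc1ccccc1)c1c(OC)cccc1CCc1ccc(OCc2ccccc2)c(Oc2ccc(CCc3cccc(OCc4ccccc4)c3)cc2)c1 | intermediate
16 | 2-{2-[4-hydroxy-3-(4-{2-[3-hydroxyphenyl]ethyl}phenoxy)phenyl]ethyl}-6-methoxybenzoic acid | COc1cccc(CCc2ccc(O)c(Oc3ccc(CCc4cccc(O)c4)cc3)c2)c1C(=O)O | intermediate
17 | 2-{4-[2-(3-hydroxyphenyl)ethyl]phenoxy}-4-[2-(3-methoxyphenyl)ethyl]phenol (achiral) | COc1cccc(CCc2ccc(O)c(Oc3ccc(CCc4cccc(O)c4)cc3)c2)c1 | target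

**Step count.** Total: 9 steps. Longest linear sequence: 8 steps (steps 2–9, from 6); the C–D phenol 5 is made in one step and joins at step 4.

**Steps most likely to fail**

1. Step 7 (Alder–Rickert benzannulation). The β-alkyl, singly activated alkyne may add too slowly at temperatures the diene survives, so that diene dimerisation or disproportionation to anisole consumes the partner, or regiocontrol may erode at high temperature. Fallback (ring A introduced as an intact aryl unit instead of being built): setting out from methyl ester 9, saponification (LiOH, THF/H2O) would give 3-[4-(benzyloxy)-3-(4-{2-[3-(benzyloxy)phenyl]ethyl}phenoxy)phenyl]propanoic acid F1. Esterification with N-hydroxyphthalimide (DIC, cat. DMAP, CH2Cl2) would give the redox-active 1,3-dioxoisoindolin-2-yl ester F2. Iron-catalysed decarboxylative Negishi arylation (Fe(acac)3, dppBz, bis(3-methoxyphenyl)zinc prepared from 3-bromoanisole, THF, rt) would then give 1-(benzyloxy)-2-(4-{2-[3-(benzyloxy)phenyl]ethyl}phenoxy)-4-[2-(3-methoxyphenyl)ethyl]benzene F3. Hydrogenolysis (H2, Pd/C) comes back to the route at target 17.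

2. Step 4 (Ullmann etherification). Oxidative addition at the hindered, electron-rich ortho-benzyloxy bromide may be slow, allowing protodebromination or ester cleavage to compete. Fallback (polarity of the ring-B partner reversed, oxidative coupling at room temperature): setting out from bromide 8, Pd-catalysed borylation with tetrahydroxydiboron (XPhos-Pd precatalyst, KOAc, MeOH, 60–80 °C) would give [2-(benzyloxy)-5-(3-methoxy-3-oxopropyl)phenyl]boronic acid F4. Chan–Lam etherification of F4 with phenol 5 (Cu(OAc)2, pyridine, 4 Å MS, CH2Cl2, air, rt) comes back to the route at 9.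

3. Step 9 (protodecarboxylation). CO2 extrusion may be incomplete for a benzoic acid with only one ortho-alkoxy group, or the free phenols may be degraded oxidatively by Ag(I) in hot DMSO. Fallback (decarboxylation moved ahead of phenol release): setting out from benzyl ester 15, hydrogenolysis over Pd/C poisoned with 2,2'-bipyridyl (H2, EtOAc/MeOH, rt), conditions known to cleave benzyl esters while sparing phenolic benzyl ethers, would give 2-{2-[4-(benzyloxy)-3-(4-{2-[3-(benzyloxy)phenyl]ethyl}phenoxy)phenyl]ethyl}-6-methoxybenzoic acid F5. Silver-catalysed protodecarboxylation of this phenol-free acid (Ag2CO3, AcOH, DMSO, 120 °C) would give 1-(benzyloxy)-2-(4-{2-[3-(benzyloxy)phenyl]ethyl}phenoxy)-4-[2-(3-methoxyphenyl)ethyl]benzene F6 (identical in structure with F3). Hydrogenolysis (H2, Pd/C) comes back to the route at target 17.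

**Further compounds**
F1 | step 7 | 3-[4-(benzyloxy)-3-(4-{2-[3-(benzyloxy)phenyl]ethyl}phenoxy)phenyl]propanoic acid | OC(=O)CCc1ccc(OCc2ccccc2)c(Oc2ccc(CCc3cccc(OCc4ccccc4)c3)cc2)c1
F2 | step 7 | 1,3-dioxoisoindolin-2-yl 3-[4-(benzyloxy)-3-(4-{2-[3-(benzyloxy)phenyl]ethyl}phenoxy)phenyl]propanoate | O=C(CCc1ccc(OCc2ccccc2)c(Oc2ccc(CCc3cccc(OCc4ccccc4)c3)cc2)c1)ON1C(=O)c2ccccc2C1=O
F3 | step 7 | 1-(benzyloxy)-2-(4-{2-[3-(benzyloxy)phenyl]ethyl}phenoxy)-4-[2-(3-methoxyphenyl)ethyl]benzene | COc1cccc(CCc2ccc(OCc3ccccc3)c(Oc3ccc(CCc4cccc(OCc5ccccc5)c4)cc3)c2)c1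
F4 | step 4 | [2-(benzyloxy)-5-(3-methoxy-3-oxopropyl)phenyl]boronic acid | COC(=O)CCc1ccc(OCc2ccccc2)c(B(O)O)c1
F5 | step 9 | 2-{2-[4-(benzyloxy)-3-(4-{2-[3-(benzyloxy)phenyl]ethyl}phenoxy)phenyl]ethyl}-6-methoxybenzoic acid | COc1cccc(CCc2ccc(OCc3ccccc3)c(Oc3ccc(CCc4cccc(OCc5ccccc5)c4)cc3)c2)c1C(=O)O
F6 | step 9 | 1-(benzyloxy)-2-(4-{2-[3-(benzyloxy)phenyl]ethyl}phenoxy)-4-[2-(3-methoxyphenyl)ethyl]benzene | COc1cccc(CCc2ccc(OCc3ccccc3)c(Oc3ccc(CCc4cccc(OCc5ccccc5)c4)cc3)c2)c1
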